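**Assumption:** 3-chloro-L-alanine methyl ester (5) is counted as its free base (8 non-hydrogen atoms); it is weighed out as the commercial hydrochloride.

**Core labels used below:** C1 (CH–N), C2 (CH2), C3 (bridgehead C–OH), C4 (bridging C=O), C5 (bridgehead CH), C6 (CH–OH), C7 and C8 (oxirane CH), C9 (CH–OH). "Exo" is the face of the C3–C8 ring away from the C2–C1–C9 bridge.

## Retrosynthetic overview

1. The oxirane is made last: target ⇐ OH-directed epoxidation of a C7=C8 ene-diol ⇐ Wharton transposition of an exo C6–C7 epoxy C8-ketone ⇐ bicyclo[3.3.1]nonene-dione.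
2. The C5–C9 bond ⇐ desymmetrising intramolecular aldol of a 2-alkyl-2-hydroxycyclohexene-1,3-dione that carries an L-α-amido aldehyde; this dione is a dearomatised resorcinol.
3. Key bond C2–C3 (CH2–aryl) ⇐ Ni-catalysed radical cross-electrophile coupling of unprotected 2-iodoresorcinol with an N-decenoyl β-haloalanine ester. The radical is at C2, so the C1 stereocentre of 3-chloro-L-alanine survives and later controls C3, C5 and C9.
4. The (E)-dec-2-enoyl chain ⇐ heptylcopper + ethyl propiolate; it is attached before the coupling, so no N-protecting group is used.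
5. Ring order: C3–C8 carbocycle (from the arene) → C1–C5/C9 ring (aldol) → oxirane.

## Route

**Step 1**
Reactants: 1, 1-bromoheptane; 2, ethyl propiolate
Product: 3, ethyl (2E)-dec-2-enoate
Conditions: Mg, THF; CuBr·SMe2, THF/Me2S, −45 °C; then 2, −78 °C; NH4Cl/MeOH quench at −78 °C
Reagents that add atoms: none
Why: Syn-carbocupration of the propiolate followed by protonation with retention puts the heptyl group trans to CO2Et, giving the (E)-enoate (organocopper conjugate addition).

**Step 2**
Reactants: 3, ethyl (2E)-dec-2-enoate
Product: 4, (2E)-dec-2-enoic acid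
Conditions: LiOH, THF/H2O, 23 °C; then 1 M HCl
Reagents that add atoms: lithium hydroxide, [Li+].[OH-] (the acid OH oxygen)
Why: Ester saponification; the conjugated (E)-alkene does not isomerise under these conditions.

**Step 3**
Reactants: 4, (2E)-dec-2-enoic acid; 5, methyl (2R)-2-amino-3-chloropropanoate (3-chloro-L-alanine methyl ester, HCl salt)
Product: 6, methyl (2R)-3-chloro-2-[(2E)-dec-2-enamido]propanoate
Conditions: EDC·HCl, HOBt, N-methylmorpholine, CH2Cl2, 0→23 °C
Reagents that add atoms: none
Why: Carbodiimide amide coupling; the weak base and low temperature avoid β-elimination, and the α-stereocentre (future C1) is untouched.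

**Step 4**
Reactants: 7, resorcinol
Product: 8, 2-iodobenzene-1,3-diol (2-iodoresorcinol)
Conditions: I2, NaHCO3, H2O, 0→23 °C
Reagents that add atoms: iodine, II
Why: Electrophilic iodination of the resorcinolate in water goes to the carbon between the two oxygens.

**Step 5 (key step)**
Reactants: 6, methyl (2R)-3-chloro-2-[(2E)-dec-2-enamido]propanoate; 8, 2-iodoresorcinol
Product: 9, methyl (2S)-2-[(2E)-dec-2-enamido]-3-(2,6-dihydroxyphenyl)propanoate (partial closure to the dihydrocoumarin lactone is harmless)
Conditions: NiBr2·glyme (10 mol %), 4,4′-di-tert-butyl-2,2′-bipyridine (10 mol %), Zn (3 equiv), NaI (1.5 equiv), DMA, 40 °C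
Reagents that add atoms: none
Why: Ni-catalysed reductive cross-electrophile coupling: iodide exchange gives the primary iodide, Ni/Zn turns it into the C2 alkyl radical, this is captured by the aryl–Ni(II) species from 8, and reductive elimination forms the C2–C3 bond; the radical is β to the stereocentre, so C1 is retained.

**Step 6**
Reactants: 9, methyl (2S)-2-[(2E)-dec-2-enamido]-3-(2,6-dihydroxyphenyl)propanoate
Product: 10, (2E)-N-[(3S)-2,5-dihydroxy-3,4-dihydro-2H-chromen-3-yl]dec-2-enamide (lactol, mixture at C2 of the chroman)
Conditions: DIBAL-H (4 equiv), CH2Cl2, −78 °C; Rochelle salt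
Reagents that add atoms: none
Why: Partial reduction of the ester (or its lactone) stops at the aluminium hemiacetal, and on work-up the aldehyde is held as the 2-hydroxychroman, which protects the α-amido aldehyde from epimerisation; the deprotonated amide is not reduced.

**Step 7**
Reactants: 10, the lactol
Product: 11, (2E)-N-[(1S,3S,4R,5R)-1,4-dihydroxy-8,9-dioxobicyclo[3.3.1]non-6-en-3-yl]dec-2-enamide
Conditions: PhI(OAc)2 (1.05 equiv), (CF3)2CHOH, 0 °C; then sat. aq NaHCO3/THF, 23 °C
Reagents that add atoms: water, O (net source of the new C3 oxygen; PhI(OAc)2 is only the oxidant)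
Why: Proposed new method: iodine(III) activates the free phenol and, in non-nucleophilic HFIP, the tethered amide carbonyl oxygen attacks the alkylated ortho carbon C3 through a six-membered ring (closest known types: Kita/Ishihara ortho-spirocyclising phenol dearomatisation and amide-oxygen participation); aqueous bicarbonate hydrolyses the imidate and lactol to a 2-alkyl-2-hydroxycyclohexene-1,3-dione whose two carbonyl arms are equivalent, and the enol then adds to the aldehyde in a Hajos–Parrish-type desymmetrising aldol in which only the arm that leaves the NH-acyl group equatorial can close (sets C3 and C5 from C1), with the aldehyde oxygen hydrogen-bonded towards the bridging carbonyl (sets the axial C9–OH).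

**Step 8**
Reactants: 11, the bicyclic ene-dione
Product: 12, (2E)-N-[(1S,2S,4S,6R,8S,9R)-6,9-dihydroxy-5,10-dioxo-3-oxatricyclo[4.3.1.0^2,4]decan-8-yl]dec-2-enamide (exo C6–C7 epoxide)
Conditions: t-BuOOH, DBU, CH2Cl2, 0 °C
Reagents that add atoms: tert-butyl hydroperoxide, CC(C)(C)OO
Why: Weitz–Scheffer nucleophilic epoxidation of the enone; the peroxide adds to C6 from the exo face because the endo face is blocked by the C2–C1–C9 bridge, which places the future C6 oxygen on the correct face.

**Step 9**
Reactants: 12, the epoxy ketone
Product: 13, (2E)-N-[(1R,2R,3S,5S,8R)-2,5,8-trihydroxy-9-oxobicyclo[3.3.1]non-6-en-3-yl]dec-2-enamide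
Conditions: N2H4·H2O, AcOH (cat.), MeOH, 0→23 °C, under N2
Reagents that add atoms: none
Why: Wharton transposition: the hydrazone of the α,β-epoxy ketone opens the epoxide and loses N2, giving the C7=C8 alkene and the C6 allylic alcohol with the C6–O configuration retained from the exo epoxide; the bridging C4 ketone, flanked by two bridgeheads, should react more slowly.

**Step 10**
Reactants: 13, the ene-diol
Product: 14, (2E)-N-[(1S,2S,4S,5S,6S,7R,8S)-1,5,7-trihydroxy-10-oxo-3-oxatricyclo[4.3.1.0^2,4]decan-8-yl]dec-2-enamide
Conditions: VO(acac)2 (5 mol %), t-BuOOH, CH2Cl2, 0→23 °C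
Reagents that add atoms: tert-butyl hydroperoxide, CC(C)(C)OO
Why: Hydroxyl-directed vanadium epoxidation: the C6 and C3 allylic hydroxyls, both on the exo (convex) face, deliver oxygen syn to give the all-cis epoxy-diol, and the electron-poor enamide alkene is left alone.

## Compound list

1 | 1-bromoheptane | CCCCCCCBr | starting material
2 | ethyl propiolate | C#CC(=O)OCC | starting material
3 | ethyl (2E)-dec-2-enoate | CCCCCCC/C=C/C(=O)OCC | intermediate
4 | (2E)-dec-2-enoic acid | CCCCCCC/C=C/C(=O)O | intermediate
5 | methyl (2R)-2-amino-3-chloropropanoate (3-chloro-L-alanine methyl ester; used as HCl salt) | N[C@@H](CCl)C(=O)OC | starting material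
6 | methyl (2R)-3-chloro-2-[(2E)-dec-2-enamido]propanoate | CCCCCCC/C=C/C(=O)N[C@@H](CCl)C(=O)OC | intermediate
7 | resorcinol | Oc1cccc(O)c1 | starting material
8 | 2-iodobenzene-1,3-diol | Oc1cccc(O)c1I | intermediate
9 | methyl (2S)-2-[(2E)-dec-2-enamido]-3-(2,6-dihydroxyphenyl)propanoate | CCCCCCC/C=C/C(=O)N[C@@H](Cc1c(O)cccc1O)C(=O)OC | intermediate
10 | (2E)-N-[(3S)-2,5-dihydroxy-3,4-dihydro-2H-chromen-3-yl]dec-2-enamide (lactol, both C2 epimers) | CCCCCCC/C=C/C(=O)N[C@H]1Cc2c(O)cccc2OC1O | intermediate
11 | (2E)-N-[(1S,3S,4R,5R)-1,4-dihydroxy-8,9-dioxobicyclo[3.3.1]non-6-en-3-yl]dec-2-enamide | CCCCCCC/C=C/C(=O)N[C@H]1C[C@@]2(O)C(=O)[C@H](C=CC2=O)[C@H]1O | intermediate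
12 | (2E)-N-[(1S,2S,4S,6R,8S,9R)-6,9-dihydroxy-5,10-dioxo-3-oxatricyclo[4.3.1.0^2,4]decan-8-yl]dec-2-enamide | CCCCCCC/C=C/C(=O)N[C@H]1C[C@@]2(O)C(=O)[C@H]([C@@H]3O[C@@H]3C2=O)[C@H]1O | intermediate
13 | (2E)-N-[(1R,2R,3S,5S,8R)-2,5,8-trihydroxy-9-oxobicyclo[3.3.1]non-6-en-3-yl]dec-2-enamide | CCCCCCC/C=C/C(=O)N[C@H]1C[C@@]2(O)C(=O)[C@H]([C@H](O)C=C2)[C@H]1O | intermediate
14 | (2E)-N-[(1S,2S,4S,5S,6S,7R,8S)-1,5,7-trihydroxy-10-oxo-3-oxatricyclo[4.3.1.0^2,4]decan-8-yl]dec-2-enamide | CCCCCCC/C=C/C(=O)N[C@H]1C[C@@]2(O)C(=O)[C@H]([C@H](O)[C@@H]3O[C@@H]32)[C@H]1O | target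

## Step count and risks

Total steps: 10. Longest linear sequence: 9 (steps 1, 2, 3, 5, 6, 7, 8, 9, 10).

Steps most likely to fail:

1. **Step 5 (radical cross-coupling).** The aryl iodide has two free ortho hydroxyls, the alkyl partner is a chloride exchanged in situ, and 6 can eliminate to the dehydroalanine or close to an oxazoline. Fallback: make the C2–C3 bond by polar C-alkylation of cyclohexane-1,3-dione with an L-serine-derived N-Boc cyclic sulfamidate, swap Boc for the decenoyl group, then hydroxylate C3 and dehydrogenate with IBX to reach the same hydroxy-dione without any arene.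
2. **Step 7 (dearomatisation and aldol cascade).** Oxidation could go para to the phenol instead of at C3, and the free α-amido aldehyde could epimerise before the aldol, which would erode the enantiomeric purity. Fallback: separate the events and change their type: IBX ortho-hydroxylative dearomatisation of ester 9 (both phenols free), then DIBAL, then a proline-type organocatalysed desymmetrising aldol.
3. **Step 9 (Wharton transposition).** Hydrazine may also attack the C4 ketone, or cleave the 2-hydroxy-1,3-dione by retro-Claisen. Fallback: drop the epoxide/hydrazine transposition; install the C6 oxygen on enone 11 by copper-catalysed conjugate borylation from the exo face and oxidation, then convert the C8 ketone to the C7=C8 alkene through its enol triflate and Pd/formate reduction before the directed epoxidation.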